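## Structural features

The target is a single tetrahydrofuran ring (O1, C2, C3, C4, C5) in which both carbons next to oxygen, C2 and C5, are plain CH2 groups. C3 carries an exocyclic secondary benzylic carbinol carbon (called C7 here) bonded to a 4-hydroxy-3,5-dimethoxyphenyl ring, and C4 carries the CH2 of a 4-hydroxy-3-methoxybenzyl group. C7, C3 and C4 are three contiguous stereocentres, all S; the two ring substituents are trans, and C7 lies outside the ring, so the ring cannot relay its configuration rigidly. The fragile groups are the two free phenols (attacked by periodate and by air under base) and the C7 hydroxyl, which sits para to an oxygen-bearing ring and ionises easily under Brønsted or Lewis acid, with loss, hydride capture or capture by a neighbouring hydroxyl. The real difficulty is twofold: the ring has no handle at C2 or C5 from which C3 and C4 could be controlled, and C7 must be set on a carbonyl whose "small" flank is a branched ring carbon. The key step uses the fact that C3 (acyl-level substituent) and C4 (benzyl substituent), trans on adjacent carbons, are the β and α carbons of a γ-butyrolactone whose carbonyl is C5 and whose γ carbon is C2, so a removable γ substituent can steer both centres. A check of the descriptors shows that the (S)-hydroxymethyl butenolide maps through a (3S,4S,5S) all-trans lactone onto the (3S,4S) ring of the target, so the structures are consistent and the readily available enantiomer is the correct one.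

## Logic of the disconnections

22 is traced to 21 by restoring three O–Si bonds (two phenols and the C7 oxygen). The phenols must be masked against periodate and the C7 oxygen against taking part in ring closure; one silyl type allows a single last step. No skeletal simplification results, but every earlier step is freed from acidic and oxidisable hydroxyls. The forward step needs buffered fluoride, so that a phenoxide next to a benzylic C–O bond does not expel it.

21 is cut at O1–C2 (O1–C5 is equivalent), giving 20. Both carbons are non-stereogenic CH2 groups, so either hydroxyl of 20 may serve as nucleophile or electrophile. The ring closure becomes a dehydration that needs neither Lewis acid nor hydride, both of which would threaten the ionisable C7–O bond. The demand is that the C7 oxygen is already blocked, otherwise it would close onto C5.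

20 is traced to 18, by way of 19, by re-attaching one carbon to C2: the C2 hydroxymethyl stems from C–C cleavage of a terminal 1,2-diol followed by reduction. This is the point where the control stereocentre and its carbon are removed, and it exposes the retron of a γ-substituted lactone. The forward step requires that no free phenol meets periodate. The C2 aldehyde must also be reduced in the same flask, because C3 next to it is epimerisable and C7 carries a β-leaving group.

18 goes back to 17 (primary O–Si bond restored) and 17 to 16 (C5–OH and the secondary C2–OH rejoined as the ester C5(=O)–O1). The lactone is the ring in which C3 and C4 can be controlled. The forward steps demand a hydride that reduces a lactone but spares silyl ethers, and an acid mild enough to remove only the primary alkyl silyl ether.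

16 goes back to 15 (C7–O–Si cut) and 15 to 14 (C7–H cut). C7 is best carried at the ketone level because that is what acyl-anion chemistry delivers, and a ketone lets a chiral reagent decide the configuration. The demand is a reducing system that tells the aryl group from the branched ring carbon and is not basic, since 14 is a β-acyloxy ketone and 15 could translactonise.

14 is traced to 13 by exchanging C7=O for the two C–S bonds of a dithiane. This reveals the umpoled carbon. The forward hydrolysis must work without mercury salts and must spare the silyl ethers and the electron-rich rings.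

13 is cut at two C–C bonds, C3–C7 and C4–CH2(aryl) in tetrahydrofuran numbering, to give 2, 6 and 10; 11 and 12 are the reactive forms. Both bonds lie on the flanks of a Michael acceptor and its enolate, so three fragments of similar size result and two stereocentres derive from one. The forward step demands 1,4- rather than 1,2-addition, attack anti to the C2 substituent, and alkylation anti to the new C3 substituent, all in one flask.

2 is traced to 1 by cutting the O–Si bond; the base in the forward step must be too weak to remove the γ-hydrogen.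

6 is traced to 4 and 5 (two C–S bonds) and 4 to 3 (O–Si bond). The silyl ether is placed first so that the phenol never meets the organolithium; the demand is an acetalisation catalyst that leaves the aryl silyl ether alone.

10 is traced to 9 (C–Br), 9 to 8 (C–H, carbonyl reduction) and 8 to 7 (O–Si). The aldehyde level of 7 is chosen because a phenol cannot be silylated reliably beside a free benzylic alcohol; this costs one hydride step. The bromination must be neutral, because 10 is an ionisable para-silyloxybenzyl bromide.

## Other disconnections considered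

Alternative 1: The ring is cut at C2–C3 and C4–C5, leaving the C3–C4 bond as the E-alkene of the aroylacryloyl oxazolidinone imide A1 and O1 with both CH2 neighbours as the parent carbonyl ylide. In the forward step CsF desilylates chloromethyl trimethylsilylmethyl ether A2, chloride leaves, and the CH2–O–CH2 dipole adds across the alkene of A1 in a (3+2) cycloaddition to give the trans-3-acyl-4-aroyltetrahydrofuran A3.
- In its favour: ring and both ring stereocentres arise in one step at the right oxidation level of C2 and C5. The trans relationship follows stereospecifically from the alkene geometry. No carbon is excised and no thiol is needed.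
- Against it here: the absolute sense rests on facial discrimination by an auxiliary at one end of a doubly activated alkene reacting with a very reactive, unstabilised dipole. Chelating Lewis acids that would lock the imide are hard to combine with fluoride. A2 is an α-chloro ether and a handling hazard. After the cycloaddition the aroyl carbonyl must be reduced to CH2 beside the imide, the imide turned into the syringyl ketone, and that ketone reduced stereoselectively.
- Comparison: on structure the alternative is better (direct ring formation, no sacrificial carbon). On mechanism the trans relationship is equally secure, but absolute control is better in the chosen plan, where the inducing centre sits on the ring next to the reacting carbon. The C7 problem is the same in both. Step economy is about equal or slightly better for the alternative, provided the facial selectivity is useful.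

Alternative 2: The cuts are O1–C5 and C3–C4, giving vinylethylene carbonate A4 as the O1–C2–C3(vinyl) unit and the aryl vinyl ketone A5 as the C4–C5 unit. In the forward step Pd2(dba)3 and a chiral phosphoramidite ionise A4 with loss of CO2 (zerovalent palladium becomes a divalent allylpalladium alkoxide). The alkoxide adds to the β carbon of A5 and the enolate closes on the substituted allyl terminus to give the 3-vinyl-4-aroyltetrahydrofuran A6.
- In its favour: catalytic enantiocontrol from achiral partners (A5 would come from 8 in two steps). C4 is α to the ketone and can equilibrate to trans, so only C3 needs kinetic control. The vinyl group is a clean precursor of C7.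
- Against it here: this annulation behaves best with acceptors that are doubly activated or leave no α-hydrogen. A simple aryl vinyl ketone polymerises easily, adds alkoxide reversibly and gives an enolate that can simply be protonated. Afterwards the ketone must be deoxygenated, the alkene cleaved to an aldehyde with an epimerisable α centre, and the syringyl group added with uncertain 1,2-induction or via oxidation and reagent-controlled reduction.
- Comparison: the alternative is better in step economy (about ten operations) and in needing neither a stoichiometric control element nor a carbon excision. It is equal in that C7 is again set late from a carbonyl. It is weaker in mechanistic security, because one catalyst-controlled step on a substrate outside the usual range carries the whole absolute configuration, whereas the chosen plan relies on two substrate-enforced trans inductions.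

Alternative 3: The cuts are C3–C4 and the bond from the benzylic CH2 to the guaiacyl ring. The redox-active ester A7 holds C7 (already as the (S)-silyl ether), the radical precursor carbon C3, C2, O1 and the allyl group; the ring comes as aryl iodide A8. In the forward step NiBr2(dme), 4,4'-di-tert-butyl-2,2'-bipyridine and Zn reduce A7; loss of CO2 and phthalimide gives the C3 radical, which closes 5-exo-trig onto the allyl ether. The new primary radical is captured by an arylnickel species from A8 to give A9, which is identical with compound 21.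
- In its favour: by far the shortest route (A9 is one fluoride step from the target), two C–C bonds and the ring in one step, C7 set early on a simple precursor, no excised carbon.
- Against it here: C3 and C4 are created in a radical cyclisation. The radical carbon itself bears the substituent, and the chair-like 5-exo transition state of such radicals usually places the two new ring substituents cis, the wrong relationship. The configuration of C3 relative to C7 also depends on acyclic 1,2-induction at a planar radical. Up to four diastereomers are possible and would be hard to separate at the stage of A9.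
- Comparison: the alternative is better in step economy and convergence and equal in the end game (same last step). It is clearly weaker in stereocontrol, which is what the chosen plan pays its extra steps for.

Key step: step 7

## Route

Remark on the chemistry: TBS = tert-butyldimethylsilyl, TIPS = triisopropylsilyl; the tetrahydrofuran numbering (O1, C2–C5, carbinol carbon C7) is used for all intermediates.

Step 1
Reactants: 1 (S)-5-(hydroxymethyl)furan-2(5H)-one
Product: 2 (S)-5-(TBS-oxymethyl)furan-2(5H)-one
Conditions: TBSCl, imidazole, CH2Cl2, 0 °C → rt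
Reagents that add atoms: tert-butyldimethylsilyl chloride, CC(C)(C)[Si](C)(C)Cl
Why: Standard imidazole-assisted silylation of a primary alcohol; imidazole is too weak a base to remove the γ-hydrogen, so the stereocentre and the double-bond position are kept.

Step 2
Reactants: 3 syringaldehyde (4-hydroxy-3,5-dimethoxybenzaldehyde)
Product: 4 3,5-dimethoxy-4-(TIPS-oxy)benzaldehyde
Conditions: TIPSCl, imidazole, DMF, rt
Reagents that add atoms: triisopropylsilyl chloride, CC(C)[Si](Cl)(C(C)C)C(C)C
Why: Silyl ether formation on a phenol made acidic by the para formyl group; the bulky TIPS group is chosen because it must survive organolithium, hydride and mild acid later.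

Step 3
Reactants: 4 3,5-dimethoxy-4-(TIPS-oxy)benzaldehyde; 5 propane-1,3-dithiol
Product: 6 2-[3,5-dimethoxy-4-(TIPS-oxy)phenyl]-1,3-dithiane
Conditions: BF3·OEt2 (10 mol %), CH2Cl2, 0 °C
Reagents that add atoms: none
Why: Lewis acid catalysed dithioacetalisation of an aromatic aldehyde; a catalytic amount of BF3·OEt2 at 0 °C should leave the hindered aryl TIPS ether intact, and the product has the acidic C2–H needed for umpolung.

Step 4
Reactants: 7 vanillin (4-hydroxy-3-methoxybenzaldehyde)
Product: 8 3-methoxy-4-(TIPS-oxy)benzaldehyde
Conditions: TIPSCl, imidazole, DMF, rt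
Reagents that add atoms: triisopropylsilyl chloride, CC(C)[Si](Cl)(C(C)C)C(C)C
Why: Same phenol silylation as in step 2; starting at the aldehyde level avoids any competition between a phenol and a benzylic alcohol.

Step 5
Reactants: 8 3-methoxy-4-(TIPS-oxy)benzaldehyde
Product: 9 [3-methoxy-4-(TIPS-oxy)phenyl]methanol
Conditions: NaBH4, MeOH, 0 °C
Reagents that add atoms: none
Why: Borohydride reduction of an aromatic aldehyde; short exposure at 0 °C leaves the aryl silyl ether untouched.

Step 6
Reactants: 9 [3-methoxy-4-(TIPS-oxy)phenyl]methanol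
Product: 10 4-(bromomethyl)-2-methoxyphenyl TIPS ether
Conditions: CBr4, PPh3, CH2Cl2, 0 °C
Reagents that add atoms: tetrabromomethane, BrC(Br)(Br)Br
Why: Appel bromination; the alkoxyphosphonium ion is displaced by bromide under neutral conditions, which suits an ionisable para-silyloxybenzylic system better than reagents that release HBr. The bromide is used directly.

Step 7
Reactants: 6 2-[3,5-dimethoxy-4-(TIPS-oxy)phenyl]-1,3-dithiane; 2 (S)-5-(TBS-oxymethyl)furan-2(5H)-one; 10 4-(bromomethyl)-2-methoxyphenyl TIPS ether
Product: 13 (3S,4S,5S)-5-(TBS-oxymethyl)-4-{2-[3,5-dimethoxy-4-(TIPS-oxy)phenyl]-1,3-dithian-2-yl}-3-[3-methoxy-4-(TIPS-oxy)benzyl]dihydrofuran-2(3H)-one (all-trans), via 2-lithio-1,3-dithiane 11 (not isolated), via lithium enolate 12 (not isolated)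
Conditions: 6, n-BuLi, THF, −78 °C; 2, −78 °C; DMPU, 10, −78 → −30 °C; aq NH4Cl
Reagents that add atoms: none
Why: n-BuLi removes the proton between the two sulfur atoms of 6 and gives the aryl-stabilised anion 11. This soft, delocalised carbanion should add in Michael fashion to the β carbon of 2 (the future C3) and not to the carbonyl, from the face opposite the γ silyloxymethyl group, which sets the first new stereocentre trans to the existing one. The lithium enolate 12 is then alkylated on carbon by 10 once DMPU (chosen over HMPA for safety) has loosened the aggregate; the very large dithianyl group shields its own face, so the benzyl group should enter trans to it and set the second stereocentre (the future C4). The closest known reaction type is the tandem conjugate addition–enolate alkylation of γ-substituted butenolides with 2-aryl-1,3-dithiane anions, the usual entry to trans-dibenzylbutyrolactone lignans. No ring is closed; the lactone ring is already present and later supplies C5, C4, C3 and C2. The step needs 1,4- over 1,2-addition (secured by the aryl-stabilised anion in THF), addition faster than removal of the γ-hydrogen of 2 (low temperature), and C- rather than O-alkylation (reactive benzylic bromide). Both new centres are controlled by adjacent ring substituents on a five-membered ring, so each induction is a simple 1,2-trans relationship.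

Step 8
Reactants: 13 (3S,4S,5S)-5-(TBS-oxymethyl)-4-{2-[3,5-dimethoxy-4-(TIPS-oxy)phenyl]-1,3-dithian-2-yl}-3-[3-methoxy-4-(TIPS-oxy)benzyl]dihydrofuran-2(3H)-one
Product: 14 (3S,4S,5S)-5-(TBS-oxymethyl)-4-[3,5-dimethoxy-4-(TIPS-oxy)benzoyl]-3-[3-methoxy-4-(TIPS-oxy)benzyl]dihydrofuran-2(3H)-one
Conditions: PhI(OCOCF3)2, NaHCO3, MeCN/H2O (9:1), 0 °C
Reagents that add atoms: water, O
Why: Oxidative dithiane hydrolysis with a trivalent iodine reagent, a mercury-free method: sulfur is activated at iodine, water adds to the thionium ion and the carbonyl is released while the sulfur chain leaves as the cyclic disulfide. Bicarbonate takes up the CF3CO2H so that the primary TBS ether survives, and it is too weak a base to open the β-acyloxy ketone by E1cB; no stereocentre is touched.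

Step 9
Reactants: 14 (3S,4S,5S)-5-(TBS-oxymethyl)-4-[3,5-dimethoxy-4-(TIPS-oxy)benzoyl]-3-[3-methoxy-4-(TIPS-oxy)benzyl]dihydrofuran-2(3H)-one
Product: 15 (3S,4R,5S)-5-(TBS-oxymethyl)-4-{(S)-[3,5-dimethoxy-4-(TIPS-oxy)phenyl](hydroxy)methyl}-3-[3-methoxy-4-(TIPS-oxy)benzyl]dihydrofuran-2(3H)-one (the C4 descriptor changes by priority only)
Conditions: 2-methyl-CBS-oxazaborolidine (20 mol %, using the enantiomer that gives 15), BH3·SMe2, THF, −20 °C; MeOH
Reagents that add atoms: none
Why: Corey–Bakshi–Shibata reduction: the ketone binds to the ring boron with the aryl group pointing away and hydride is delivered from the nitrogen-bound borane to one face, which with the chosen catalyst enantiomer should give the (S)-carbinol. The ring carbon next to the carbonyl is flanked by two trans CH2X branches of similar size, so the substrate bias should be small and the catalyst should decide C7. Borane does not reduce the lactone at this temperature, and the non-basic medium avoids translactonisation and E1cB opening.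

Step 10
Reactants: 15 (3S,4R,5S)-5-(TBS-oxymethyl)-4-{(S)-[3,5-dimethoxy-4-(TIPS-oxy)phenyl](hydroxy)methyl}-3-[3-methoxy-4-(TIPS-oxy)benzyl]dihydrofuran-2(3H)-one
Product: 16 (3S,4S,5S)-5-(TBS-oxymethyl)-4-{(S)-[3,5-dimethoxy-4-(TIPS-oxy)phenyl](TIPS-oxy)methyl}-3-[3-methoxy-4-(TIPS-oxy)benzyl]dihydrofuran-2(3H)-one
Conditions: TIPSOTf, 2,6-lutidine, CH2Cl2, 0 °C → rt
Reagents that add atoms: triisopropylsilyl trifluoromethanesulfonate, CC(C)[Si](OS(=O)(=O)C(F)(F)F)(C(C)C)C(C)C
Why: Silylation with a silyl triflate and a hindered pyridine base, the usual method for hindered secondary alcohols; the conditions are non-nucleophilic, so the lactone stays closed and C7 is not touched.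

Step 11
Reactants: 16 (3S,4S,5S)-5-(TBS-oxymethyl)-4-{(S)-[3,5-dimethoxy-4-(TIPS-oxy)phenyl](TIPS-oxy)methyl}-3-[3-methoxy-4-(TIPS-oxy)benzyl]dihydrofuran-2(3H)-one
Product: 17 (2S,3S,4S)-5-(TBS-oxy)-3-{(S)-[3,5-dimethoxy-4-(TIPS-oxy)phenyl](TIPS-oxy)methyl}-2-[3-methoxy-4-(TIPS-oxy)benzyl]pentane-1,4-diol
Conditions: LiBH4, THF, 0 °C → rt
Reagents that add atoms: none
Why: Hydride reduction of a lactone to the diol; LiBH4 is strong enough for the lactone, is easier to handle than LiAlH4, and should not cleave alkyl or aryl silyl ethers or cause silyl migration at this temperature. No stereocentre is affected.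

Step 12
Reactants: 17 (2S,3S,4S)-5-(TBS-oxy)-3-{(S)-[3,5-dimethoxy-4-(TIPS-oxy)phenyl](TIPS-oxy)methyl}-2-[3-methoxy-4-(TIPS-oxy)benzyl]pentane-1,4-diol
Product: 18 (2S,3S,4S)-3-{(S)-[3,5-dimethoxy-4-(TIPS-oxy)phenyl](TIPS-oxy)methyl}-4-[3-methoxy-4-(TIPS-oxy)benzyl]pentane-1,2,5-triol
Conditions: CSA (10 mol %), MeOH/CH2Cl2, 0 °C
Reagents that add atoms: none
Why: Acid-catalysed methanolysis of a primary alkyl TBS ether; under Brønsted acid a primary alkyl TBS ether is far more labile than a secondary TIPS or an aryl TIPS ether, the reverse of the order under fluoride or base, so only this group should be removed.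

Step 13
Reactants: 18 (2S,3S,4S)-3-{(S)-[3,5-dimethoxy-4-(TIPS-oxy)phenyl](TIPS-oxy)methyl}-4-[3-methoxy-4-(TIPS-oxy)benzyl]pentane-1,2,5-triol
Product: 20 (2S,3S)-2-{(S)-[3,5-dimethoxy-4-(TIPS-oxy)phenyl](TIPS-oxy)methyl}-3-[3-methoxy-4-(TIPS-oxy)benzyl]butane-1,4-diol, via lactol 19 (not isolated)
Conditions: NaIO4, THF/pH 7 buffer, 0 °C; then NaBH4, 0 °C
Reagents that add atoms: none
Why: Malaprade glycol cleavage of the terminal 1,2-diol gives the C2 aldehyde, which is trapped at once by the C5 hydroxyl as lactol 19. Borohydride then reduces the open form to the primary alcohol before C3 can epimerise or the β-silyloxy group can eliminate; the phenols are silylated and therefore inert to periodate.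

Step 14
Reactants: 20 (2S,3S)-2-{(S)-[3,5-dimethoxy-4-(TIPS-oxy)phenyl](TIPS-oxy)methyl}-3-[3-methoxy-4-(TIPS-oxy)benzyl]butane-1,4-diol
Product: 21 (3S,4S)-3-{(S)-[3,5-dimethoxy-4-(TIPS-oxy)phenyl](TIPS-oxy)methyl}-4-[3-methoxy-4-(TIPS-oxy)benzyl]tetrahydrofuran
Conditions: PPh3, DIAD, THF, 0 °C → rt
Reagents that add atoms: none
Why: Mitsunobu cyclodehydration of a 1,4-diol: one primary hydroxyl becomes an alkoxyphosphonium leaving group and the other displaces it in a 5-exo-tet closure. Both carbinol carbons are CH2 groups, so it does not matter which is activated, no stereocentre is involved, and no acid or hydride that could ionise the C7–O bond is present.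

Step 15
Reactants: 21 (3S,4S)-3-{(S)-[3,5-dimethoxy-4-(TIPS-oxy)phenyl](TIPS-oxy)methyl}-4-[3-methoxy-4-(TIPS-oxy)benzyl]tetrahydrofuran
Product: 22 (S)-(4-hydroxy-3,5-dimethoxyphenyl)[(3S,4S)-4-(4-hydroxy-3-methoxybenzyl)tetrahydrofuran-3-yl]methanol
Conditions: TBAF, AcOH, THF, 0 °C → rt
Reagents that add atoms: none
Why: Fluoride cleavage of all three Si–O bonds, driven by the strong Si–F bond; acetic acid buffers the phenoxides so that the para-hydroxybenzylic alcohol does not eliminate to a quinone methide, and no stereocentre is affected.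

## Compound list

1 | (S)-5-(hydroxymethyl)furan-2(5H)-one | O=C1C=C[C@@H](CO)O1 | starting material
2 | (S)-5-(TBS-oxymethyl)furan-2(5H)-one | O=C1C=C[C@@H](CO[Si](C)(C)C(C)(C)C)O1 | intermediate
3 | syringaldehyde | COc1cc(C=O)cc(OC)c1O | starting material
4 | 3,5-dimethoxy-4-(TIPS-oxy)benzaldehyde | COc1cc(C=O)cc(OC)c1O[Si](C(C)C)(C(C)C)C(C)C | intermediate
5 | propane-1,3-dithiol | SCCCS | starting material
6 | 2-[3,5-dimethoxy-4-(TIPS-oxy)phenyl]-1,3-dithiane | COc1cc(C2SCCCS2)cc(OC)c1O[Si](C(C)C)(C(C)C)C(C)C | intermediate
7 | vanillin | COc1cc(C=O)ccc1O | starting material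
8 | 3-methoxy-4-(TIPS-oxy)benzaldehyde | COc1cc(C=O)ccc1O[Si](C(C)C)(C(C)C)C(C)C | intermediate
9 | [3-methoxy-4-(TIPS-oxy)phenyl]methanol | COc1cc(CO)ccc1O[Si](C(C)C)(C(C)C)C(C)C | intermediate
10 | 4-(bromomethyl)-2-methoxyphenyl TIPS ether | COc1cc(CBr)ccc1O[Si](C(C)C)(C(C)C)C(C)C | intermediate
11 | 2-lithio-2-[3,5-dimethoxy-4-(TIPS-oxy)phenyl]-1,3-dithiane (formed in the flask) | [Li]C1(SCCCS1)c1cc(OC)c(O[Si](C(C)C)(C(C)C)C(C)C)c(OC)c1 | intermediate
12 | lithium enolate of (4S,5S)-5-(TBS-oxymethyl)-4-{2-[3,5-dimethoxy-4-(TIPS-oxy)phenyl]-1,3-dithian-2-yl}dihydrofuran-2(3H)-one (formed in the flask) | [Li]OC1=C[C@H](C2(SCCCS2)c2cc(OC)c(O[Si](C(C)C)(C(C)C)C(C)C)c(OC)c2)[C@@H](CO[Si](C)(C)C(C)(C)C)O1 | intermediate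
13 | (3S,4S,5S)-5-(TBS-oxymethyl)-4-{2-[3,5-dimethoxy-4-(TIPS-oxy)phenyl]-1,3-dithian-2-yl}-3-[3-methoxy-4-(TIPS-oxy)benzyl]dihydrofuran-2(3H)-one | COc1cc(C[C@@H]2C(=O)O[C@H](CO[Si](C)(C)C(C)(C)C)[C@H]2C3(SCCCS3)c3cc(OC)c(O[Si](C(C)C)(C(C)C)C(C)C)c(OC)c3)ccc1O[Si](C(C)C)(C(C)C)C(C)C | intermediate
14 | (3S,4S,5S)-5-(TBS-oxymethyl)-4-[3,5-dimethoxy-4-(TIPS-oxy)benzoyl]-3-[3-methoxy-4-(TIPS-oxy)benzyl]dihydrofuran-2(3H)-one | COc1cc(C[C@@H]2C(=O)O[C@H](CO[Si](C)(C)C(C)(C)C)[C@H]2C(=O)c2cc(OC)c(O[Si](C(C)C)(C(C)C)C(C)C)c(OC)c2)ccc1O[Si](C(C)C)(C(C)C)C(C)C | intermediate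
15 | (3S,4R,5S)-5-(TBS-oxymethyl)-4-{(S)-[3,5-dimethoxy-4-(TIPS-oxy)phenyl](hydroxy)methyl}-3-[3-methoxy-4-(TIPS-oxy)benzyl]dihydrofuran-2(3H)-one | COc1cc(C[C@@H]2C(=O)O[C@H](CO[Si](C)(C)C(C)(C)C)[C@H]2[C@H](O)c2cc(OC)c(O[Si](C(C)C)(C(C)C)C(C)C)c(OC)c2)ccc1O[Si](C(C)C)(C(C)C)C(C)C | intermediate
16 | (3S,4S,5S)-5-(TBS-oxymethyl)-4-{(S)-[3,5-dimethoxy-4-(TIPS-oxy)phenyl](TIPS-oxy)methyl}-3-[3-methoxy-4-(TIPS-oxy)benzyl]dihydrofuran-2(3H)-one | COc1cc(C[C@@H]2C(=O)O[C@H](CO[Si](C)(C)C(C)(C)C)[C@H]2[C@H](O[Si](C(C)C)(C(C)C)C(C)C)c2cc(OC)c(O[Si](C(C)C)(C(C)C)C(C)C)c(OC)c2)ccc1O[Si](C(C)C)(C(C)C)C(C)C | intermediate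
17 | (2S,3S,4S)-5-(TBS-oxy)-3-{(S)-[3,5-dimethoxy-4-(TIPS-oxy)phenyl](TIPS-oxy)methyl}-2-[3-methoxy-4-(TIPS-oxy)benzyl]pentane-1,4-diol | COc1cc(C[C@H](CO)[C@@H]([C@H](O)CO[Si](C)(C)C(C)(C)C)[C@H](O[Si](C(C)C)(C(C)C)C(C)C)c2cc(OC)c(O[Si](C(C)C)(C(C)C)C(C)C)c(OC)c2)ccc1O[Si](C(C)C)(C(C)C)C(C)C | intermediate
18 | (2S,3S,4S)-3-{(S)-[3,5-dimethoxy-4-(TIPS-oxy)phenyl](TIPS-oxy)methyl}-4-[3-methoxy-4-(TIPS-oxy)benzyl]pentane-1,2,5-triol | COc1cc(C[C@H](CO)[C@@H]([C@H](O)CO)[C@H](O[Si](C(C)C)(C(C)C)C(C)C)c2cc(OC)c(O[Si](C(C)C)(C(C)C)C(C)C)c(OC)c2)ccc1O[Si](C(C)C)(C(C)C)C(C)C | intermediate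
19 | (3R,4S)-3-{(S)-[3,5-dimethoxy-4-(TIPS-oxy)phenyl](TIPS-oxy)methyl}-4-[3-methoxy-4-(TIPS-oxy)benzyl]tetrahydrofuran-2-ol (lactol, both anomers, formed in the flask) | COc1cc(C[C@@H]2COC(O)[C@H]2[C@H](O[Si](C(C)C)(C(C)C)C(C)C)c2cc(OC)c(O[Si](C(C)C)(C(C)C)C(C)C)c(OC)c2)ccc1O[Si](C(C)C)(C(C)C)C(C)C | intermediate
20 | (2S,3S)-2-{(S)-[3,5-dimethoxy-4-(TIPS-oxy)phenyl](TIPS-oxy)methyl}-3-[3-methoxy-4-(TIPS-oxy)benzyl]butane-1,4-diol | COc1cc(C[C@H](CO)[C@@H](CO)[C@H](O[Si](C(C)C)(C(C)C)C(C)C)c2cc(OC)c(O[Si](C(C)C)(C(C)C)C(C)C)c(OC)c2)ccc1O[Si](C(C)C)(C(C)C)C(C)C | intermediate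
21 | (3S,4S)-3-{(S)-[3,5-dimethoxy-4-(TIPS-oxy)phenyl](TIPS-oxy)methyl}-4-[3-methoxy-4-(TIPS-oxy)benzyl]tetrahydrofuran | COc1cc(C[C@@H]2COC[C@H]2[C@H](O[Si](C(C)C)(C(C)C)C(C)C)c2cc(OC)c(O[Si](C(C)C)(C(C)C)C(C)C)c(OC)c2)ccc1O[Si](C(C)C)(C(C)C)C(C)C | intermediate
22 | (S)-(4-hydroxy-3,5-dimethoxyphenyl)[(3S,4S)-4-(4-hydroxy-3-methoxybenzyl)tetrahydrofuran-3-yl]methanol | COc1cc(C[C@@H]2COC[C@H]2[C@H](O)c2cc(OC)c(O)c(OC)c2)ccc1O | target

## Step count and risks

Total: 15 steps. Longest linear sequence: 12 steps (steps 4 to 15, from 7 through 8, 9, 10, 13, 14, 15, 16, 17, 18, 20 and 21 to 22).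

Least certain steps:

Step 7 (key step). Proton transfer from the γ-position of 2 to 11 may compete with conjugate addition. C-alkylation of the crowded enolate 12 may be slow, so that part of it is only protonated on work-up, and trans selectivity in the alkylation may be incomplete. Fallback: the two bond formations are separated. Setting out from 2 and 6, the conjugate addition is run alone and quenched with NH4Cl to give (4S,5S)-5-(TBS-oxymethyl)-4-{2-[3,5-dimethoxy-4-(TIPS-oxy)phenyl]-1,3-dithian-2-yl}dihydrofuran-2(3H)-one F1. After purification, F1 is deprotonated with LiN(SiMe3)2 in THF/DMPU at −78 °C and alkylated with 10 trans to the dithianyl group, which comes back to the route at 13.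

Step 8. Hydrolysis may be slow because the dithiane carbon is fully substituted and buried. The iodine reagent may also oxidise the electron-rich rings, and liberated acid may remove the primary TBS ether. Fallback: two-stage removal through the sulfoxide. Setting out from 13, mCPBA (1 equiv, CH2Cl2, −78 °C) oxidises one sulfur to give the dithiane 1-oxide of 13 (sulfoxide diastereomers) F2. Pummerer-type activation of F2 with (CF3CO)2O and 2,6-lutidine, then aqueous NaHCO3, cleaves the weakened C–S bond and should return to the route at 14.

Step 9. Facial selectivity may be poor, because the smaller flank of the ketone is a branched ring carbon and the catalyst's distinction between aryl and alkyl is weaker than for methyl ketones; any residual substrate bias could oppose the catalyst. Fallback: catalyst control is replaced by separation and recycling. Setting out from 14, reduction with NaBH4 and CeCl3·7H2O in MeOH at −40 °C gives both C7 epimers, which are separated by chromatography. The desired epimer is 15, where the route is rejoined; the unwanted (3S,4R,5S)-5-(TBS-oxymethyl)-4-{(R)-[3,5-dimethoxy-4-(TIPS-oxy)phenyl](hydroxy)methyl}-3-[3-methoxy-4-(TIPS-oxy)benzyl]dihydrofuran-2(3H)-one F3 is returned to 14 with Dess–Martin periodinane (CH2Cl2, NaHCO3).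

Step 12. Acid may ionise the C7–O bond, with capture by the free C5 hydroxyl (closing the wrong C7–O–C5 ring) or by methanol; prolonged exposure may also remove aryl silyl ethers. Fallback: the order is changed so that no hydroxyl is positioned for such capture. Setting out from 16, the primary TBS ether is removed at the lactone stage with pyridine-buffered HF·pyridine in THF at 0 °C to give (3S,4S,5S)-5-(hydroxymethyl)-4-{(S)-[3,5-dimethoxy-4-(TIPS-oxy)phenyl](TIPS-oxy)methyl}-3-[3-methoxy-4-(TIPS-oxy)benzyl]dihydrofuran-2(3H)-one F4. LiBH4 reduction of F4 then gives the triol directly, rejoining the route at 18.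

Step 14. Closure may be slow or incomplete because the nucleophile is an unactivated primary alcohol, with alkylation of the reduced azodicarboxylate as a side reaction. Fallback: reductive etherification instead of dehydration. Setting out from 18, the periodate cleavage is worked up without borohydride to isolate lactol 19, which is reduced with Et3SiH and BF3·OEt2 in CH2Cl2 at −78 °C (oxocarbenium ion reduction) to come back at 21. This needs no new compound, but it exposes the C7 silyl ether to a Lewis acid and is therefore held in reserve.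

## Further compounds

F1 | step 7 | (4S,5S)-5-(TBS-oxymethyl)-4-{2-[3,5-dimethoxy-4-(TIPS-oxy)phenyl]-1,3-dithian-2-yl}dihydrofuran-2(3H)-one | O=C1C[C@H](C2(SCCCS2)c2cc(OC)c(O[Si](C(C)C)(C(C)C)C(C)C)c(OC)c2)[C@@H](CO[Si](C)(C)C(C)(C)C)O1
F2 | step 8 | dithiane 1-oxide of 13 (sulfoxide diastereomers) | COc1cc(C[C@@H]2C(=O)O[C@H](CO[Si](C)(C)C(C)(C)C)[C@H]2C3(SCCCS3=O)c3cc(OC)c(O[Si](C(C)C)(C(C)C)C(C)C)c(OC)c3)ccc1O[Si](C(C)C)(C(C)C)C(C)C
F3 | step 9 | (3S,4R,5S)-5-(TBS-oxymethyl)-4-{(R)-[3,5-dimethoxy-4-(TIPS-oxy)phenyl](hydroxy)methyl}-3-[3-methoxy-4-(TIPS-oxy)benzyl]dihydrofuran-2(3H)-one | COc1cc(C[C@@H]2C(=O)O[C@H](CO[Si](C)(C)C(C)(C)C)[C@H]2[C@@H](O)c2cc(OC)c(O[Si](C(C)C)(C(C)C)C(C)C)c(OC)c2)ccc1O[Si](C(C)C)(C(C)C)C(C)C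
F4 | step 12 | (3S,4S,5S)-5-(hydroxymethyl)-4-{(S)-[3,5-dimethoxy-4-(TIPS-oxy)phenyl](TIPS-oxy)methyl}-3-[3-methoxy-4-(TIPS-oxy)benzyl]dihydrofuran-2(3H)-one | COc1cc(C[C@@H]2C(=O)O[C@H](CO)[C@H]2[C@H](O[Si](C(C)C)(C(C)C)C(C)C)c2cc(OC)c(O[Si](C(C)C)(C(C)C)C(C)C)c(OC)c2)ccc1O[Si](C(C)C)(C(C)C)C(C)C
F0 | step 14 | none | none
A1 | alternative 1 | (S)-4-benzyl-3-{(E)-4-[3-methoxy-4-(TIPS-oxy)phenyl]-4-oxobut-2-enoyl}oxazolidin-2-one | COc1cc(C(=O)/C=C/C(=O)N2[C@@H](Cc3ccccc3)COC2=O)ccc1O[Si](C(C)C)(C(C)C)C(C)C
A2 | alternative 1 | chloromethyl (trimethylsilyl)methyl ether | C[Si](C)(C)COCCl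
A3 | alternative 1 | (S)-4-benzyl-3-{(3S,4S)-4-[3-methoxy-4-(TIPS-oxy)benzoyl]tetrahydrofuran-3-carbonyl}oxazolidin-2-one | COc1cc(C(=O)[C@@H]2COC[C@H]2C(=O)N2[C@@H](Cc3ccccc3)COC2=O)ccc1O[Si](C(C)C)(C(C)C)C(C)C
A4 | alternative 2 | 4-vinyl-1,3-dioxolan-2-one (vinylethylene carbonate, racemic) | C=CC1COC(=O)O1
A5 | alternative 2 | 1-[3-methoxy-4-(TIPS-oxy)phenyl]prop-2-en-1-one | COc1cc(C(=O)C=C)ccc1O[Si](C(C)C)(C(C)C)C(C)C
A6 | alternative 2 | [(3S,4S)-4-ethenyltetrahydrofuran-3-yl][3-methoxy-4-(TIPS-oxy)phenyl]methanone | COc1cc(C(=O)[C@@H]2COC[C@H]2C=C)ccc1O[Si](C(C)C)(C(C)C)C(C)C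
A7 | alternative 3 | 1,3-dioxoisoindolin-2-yl (3S)-2-[(allyloxy)methyl]-3-[3,5-dimethoxy-4-(TIPS-oxy)phenyl]-3-(TIPS-oxy)propanoate (both C2 epimers) | C=CCOCC(C(=O)ON1C(=O)c2ccccc2C1=O)[C@H](O[Si](C(C)C)(C(C)C)C(C)C)c1cc(OC)c(O[Si](C(C)C)(C(C)C)C(C)C)c(OC)c1
A8 | alternative 3 | (4-iodo-2-methoxyphenoxy)triisopropylsilane | COc1cc(I)ccc1O[Si](C(C)C)(C(C)C)C(C)C
A9 | alternative 3 | (3S,4S)-3-{(S)-[3,5-dimethoxy-4-(TIPS-oxy)phenyl](TIPS-oxy)methyl}-4-[3-methoxy-4-(TIPS-oxy)benzyl]tetrahydrofuran (identical with 21) | COc1cc(C[C@@H]2COC[C@H]2[C@H](O[Si](C(C)C)(C(C)C)C(C)C)c2cc(OC)c(O[Si](C(C)C)(C(C)C)C(C)C)c(OC)c2)ccc1O[Si](C(C)C)(C(C)C)C(C)C
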